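**Retrosynthetic overview**
1. The exocyclic methylene comes from a C6 ketone, the cis-4,5-diol from α-face dihydroxylation of a cyclohept-4-en-6-one, and that enone from allylic C–H oxidation of a cycloheptene.
2. The C8–O ester bond and the C8a–H bond are made together by anti-Markovnikov addition of 3-methylbutanoic acid across a C8=C8a alkene (key C–O bond formation, new).
3. That alkene comes from dehydration of a bicyclic aldol, and the tertiary carbinol from isopropyl addition to the resulting enone.
4. The five-membered ring is bought (3-methylcyclopent-2-en-1-one); its quaternary centre is set by enantioselective conjugate vinylation with aldol trapping by pent-4-enal.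
5. The seven-membered ring is closed second, by ring-closing metathesis.

Assumption: bicyclic compounds carry azulene numbering (C1 carbinol or carbonyl carbon of the five-membered ring, C3a methyl-bearing fusion carbon, C8a the other fusion carbon); metal alkoxides and the osmate ester that are only hydrolysed on work-up are not numbered. The angular methyl is taken as β.

**Step 1**
Reactants: 1 3-methylcyclopent-2-en-1-one; 2 vinylmagnesium bromide; 3 pent-4-enal
Product: 6 (3R)-3-ethenyl-2-(1-hydroxypent-4-en-1-yl)-3-methylcyclopentan-1-one (C2/C1′ diastereomer mixture), via dimethyl(vinyl)aluminium 4 (not isolated), via aluminium enolate 5 (not isolated)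
Conditions: 2, Me2AlCl, Et2O, 0 °C; then 1, copper thiophene-2-carboxylate (CuTC, 5 mol %), chiral phosphinamine ligand Ph2P–N[CH(CH3)(2-naphthyl)]2 (10 mol %, enantiomer that gives 5), −30 °C; then 3, −78 → −30 °C; aq. Rochelle salt
Reagents that add atoms: none
Why: Copper-catalysed enantioselective conjugate addition of an alkenylalane to a β-substituted cyclic enone sets the quaternary centre under ligand control and gives the regiodefined enolate 5, which is trapped at C2 by aldol addition; the two further stereocentres are erased in step 3, so their ratio does not matter.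

**Step 2**
Reactants: 6
Product: 7 (3aR)-8-hydroxy-3a-methyl-3,3a,6,7,8,8a-hexahydroazulen-1(2H)-one (C8/C8a diastereomer mixture)
Conditions: second-generation Hoveyda–Grubbs catalyst (5 mol %), CH2Cl2 (5 mM), 40 °C
Reagents that add atoms: none
Why: Ring-closing metathesis between the vinyl group on the quaternary carbon and the terminal alkene closes the seven-membered ring with loss of ethene; all diastereomers converge in step 3.

**Step 3**
Reactants: 7
Product: 9 (3aR)-3a-methyl-3,3a,6,7-tetrahydroazulen-1(2H)-one, via mesylate 8 (not isolated)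
Conditions: MsCl, Et3N, CH2Cl2, 0 °C; then DBU, rt
Reagents that add atoms: none
Why: Mesylation and E1cB elimination (aldol dehydration) can place the new alkene only between C8 and C8a, conjugated with the ketone, and removes both undefined stereocentres.

**Step 4**
Reactants: 9; 10 isopropylmagnesium chloride
Product: 11 (1R,3aR)-3a-methyl-1-(propan-2-yl)-1,2,3,3a,6,7-hexahydroazulen-1-ol
Conditions: LaCl3·2LiCl (30 mol %), THF, −78 → 0 °C; then H2O
Reagents that add atoms: none
Why: Lanthanum-promoted Grignard 1,2-addition to the enone carbonyl avoids conjugate addition and enolisation; the nucleophile enters on the α-face, opposite the pseudo-axial angular methyl, so the new hydroxyl is cis to that methyl (1R).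

**Step 5**
Reactants: 11; 12 3-methylbutanoic acid
Product: 13 (1R,3aR,8S,8aS)-1-hydroxy-3a-methyl-1-(propan-2-yl)-1,2,3,3a,6,7,8,8a-octahydroazulen-8-yl 3-methylbutanoate
Conditions: 9-mesityl-10-methylacridinium tetrafluoroborate (5 mol %), PhSH (20 mol %), 2,6-lutidine (25 mol %), 12 (5 equiv), 1,2-dichloroethane, 450 nm LEDs, 23 °C
Reagents that add atoms: none
Why: Proposed new method: the excited acridinium should oxidise the more electron-rich trisubstituted C8=C8a alkene (not the cis-disubstituted C4=C5 alkene) to its radical cation; the carboxylate adds at the less substituted C8 on the α-face, away from the axial 3a-methyl and C1 hydroxyl that flank the β-face, and the resulting tertiary C8a radical takes hydrogen from PhSH on the same α-face, so the ester C–O bond, the C8 stereocentre and the trans ring fusion are set in one operation; the closest known reaction type is the acridinium/thiol photoredox anti-Markovnikov addition of carboxylic acids to simple trisubstituted alkenes, which has not been used on a hydroxyl-bearing diene to control a ring-fusion centre.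

**Step 6**
Reactants: 13
Product: 15 (1R,3aR,8S,8aS)-1-hydroxy-3a-methyl-6-oxo-1-(propan-2-yl)-1,2,3,3a,6,7,8,8a-octahydroazulen-8-yl 3-methylbutanoate, via allylic tert-butyl peroxide 14 (not isolated)
Conditions: Rh2(cap)4 (cap = caprolactamate, 1 mol %), tBuOOH (5 equiv), K2CO3 (cat.), CH2Cl2, rt
Reagents that add atoms: tert-butyl hydroperoxide, CC(C)(C)OO
Why: Dirhodium caprolactamate/TBHP allylic C–H oxidation: C6 is the only allylic C–H position of the ring alkene (the other allylic carbon is quaternary), the allyl radical is trapped by the peroxyl radical at the less hindered C6, and the mixed peroxide collapses to the enone.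

**Step 7**
Reactants: 15
Product: 16 (1R,3aS,4S,5S,8S,8aS)-1,4,5-trihydroxy-3a-methyl-6-oxo-1-(propan-2-yl)decahydroazulen-8-yl 3-methylbutanoate
Conditions: K2OsO2(OH)4 (5 mol %), NMO (1.5 equiv), citric acid (1 equiv), tBuOH/H2O 1:1, rt
Reagents that add atoms: N-methylmorpholine N-oxide, C[N+]1([O-])CCOCC1; water, O
Why: Upjohn syn-dihydroxylation (citric acid variant for electron-poor alkenes); OsO4 adds to the enone on the α-face, away from the axial 3a-methyl on the neighbouring carbon, giving the cis-4,5-diol with both hydroxyls trans to that methyl.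

**Step 8**
Reactants: 16
Product: 17 (1R,3aS,4S,5R,8S,8aS)-1,4,5-trihydroxy-3a-methyl-6-methylidene-1-(propan-2-yl)decahydroazulen-8-yl 3-methylbutanoate (target)
Conditions: Zn, CH2Br2, TiCl4, THF/CH2Cl2, 0 °C → rt (excess); aq. NaHCO3
Reagents that add atoms: dibromomethane, BrCBr
Why: Lombardo methylenation: the non-basic zinc/titanium methylene reagent olefinates the ketone without enolisation, so the α-hydroxy stereocentre, the β-acyloxy group and the ester survive, with excess reagent covering the three free hydroxyls.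

**Compound list**
1 | 3-methylcyclopent-2-en-1-one | CC1=CC(=O)CC1 | starting material
2 | vinylmagnesium bromide | C=C[Mg]Br | starting material
3 | pent-4-enal | C=CCCC=O | starting material
4 | dimethyl(vinyl)aluminium | C=C[Al](C)C | intermediate
5 | dimethylaluminium (3R)-3-ethenyl-3-methylcyclopent-1-en-1-olate | C=C[C@@]1(C)CCC(O[Al](C)C)=C1 | intermediate
6 | (3R)-3-ethenyl-2-(1-hydroxypent-4-en-1-yl)-3-methylcyclopentan-1-one, diastereomer mixture at C2 and C1′ | C=CCCC(O)C1[C@](C)(CCC1=O)C=C | intermediate
7 | (3aR)-8-hydroxy-3a-methyl-3,3a,6,7,8,8a-hexahydroazulen-1(2H)-one, diastereomer mixture at C8 and C8a | C1CC(O)C2[C@](C)(CCC2=O)C=C1 | intermediate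
8 | 8-O-methanesulfonate of 7 | C1CC(OS(C)(=O)=O)C2[C@](C)(CCC2=O)C=C1 | intermediate
9 | (3aR)-3a-methyl-3,3a,6,7-tetrahydroazulen-1(2H)-one | C1CC=C2[C@](C)(CCC2=O)C=C1 | intermediate
10 | isopropylmagnesium chloride | CC(C)[Mg]Cl | starting material
11 | (1R,3aR)-3a-methyl-1-(propan-2-yl)-1,2,3,3a,6,7-hexahydroazulen-1-ol | C1CC=C2[C@](C)(CC[C@@]2(O)C(C)C)C=C1 | intermediate
12 | 3-methylbutanoic acid | CC(C)CC(=O)O | starting material
13 | (1R,3aR,8S,8aS)-1-hydroxy-3a-methyl-1-(propan-2-yl)-1,2,3,3a,6,7,8,8a-octahydroazulen-8-yl 3-methylbutanoate | C1C[C@H](OC(=O)CC(C)C)[C@@H]2[C@](C)(CC[C@@]2(O)C(C)C)C=C1 | intermediate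
14 | 6-(tert-butylperoxy) derivative of 13 (C6 configuration undefined) | CC(C)(C)OOC1C[C@H](OC(=O)CC(C)C)[C@@H]2[C@](C)(CC[C@@]2(O)C(C)C)C=C1 | intermediate
15 | (1R,3aR,8S,8aS)-1-hydroxy-3a-methyl-6-oxo-1-(propan-2-yl)-1,2,3,3a,6,7,8,8a-octahydroazulen-8-yl 3-methylbutanoate | O=C1C[C@H](OC(=O)CC(C)C)[C@@H]2[C@](C)(CC[C@@]2(O)C(C)C)C=C1 | intermediate
16 | (1R,3aS,4S,5S,8S,8aS)-1,4,5-trihydroxy-3a-methyl-6-oxo-1-(propan-2-yl)decahydroazulen-8-yl 3-methylbutanoate | O=C1C[C@H](OC(=O)CC(C)C)[C@@H]2[C@](C)(CC[C@@]2(O)C(C)C)[C@H](O)[C@@H]1O | intermediate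
17 | (1R,3aS,4S,5R,8S,8aS)-1,4,5-trihydroxy-3a-methyl-6-methylidene-1-(propan-2-yl)decahydroazulen-8-yl 3-methylbutanoate | C=C1C[C@H](OC(=O)CC(C)C)[C@@H]2[C@](C)(CC[C@@]2(O)C(C)C)[C@H](O)[C@@H]1O | target

**Totals**
Total step count: 8. Longest linear sequence: 8 steps (from 1).

**Steps most likely to fail**

Step 5 (the new reaction). The α-face selectivity at C8 and C8a is unproven, the second alkene may also be oxidised, and the tertiary allylic alcohol may ionise in acid. The fallback sets out from 9 and comes back at 13. Weitz–Scheffer epoxidation of 9 (H2O2, NaOH, MeOH, 0 °C) on the α-face gives (3aR,8S,8aR)-8,8a-epoxy-3a-methyl-3,3a,6,7,8,8a-hexahydroazulen-1(2H)-one F1. SmI2 (THF/MeOH, −78 °C) cleaves the Cα–O bond and the samarium enolate is protonated on the α-face to give (3aR,8S,8aS)-8-hydroxy-3a-methyl-3,3a,6,7,8,8a-hexahydroazulen-1(2H)-one F2. Isopropylmagnesium chloride with LaCl3·2LiCl then gives (1R,3aR,8S,8aS)-3a-methyl-1-(propan-2-yl)-1,2,3,3a,6,7,8,8a-octahydroazulene-1,8-diol F3. Acylation of the secondary hydroxyl alone (3-methylbutanoic anhydride, DMAP, pyridine) gives 13.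

Step 6. The peroxyl radical may be trapped at C4, giving the transposed enone. The fallback sets out from 13 and comes back at 15. SeO2 (cat.)/tBuOOH in CH2Cl2 hydroxylates C6 by an ene reaction followed by a 2,3-sigmatropic shift, which returns the alkene to C4=C5, giving the 6-hydroxy derivative of 13 F4. Dess–Martin periodinane then gives 15.

Step 8. Methylenation beside two free hydroxyls and a β-acyloxy group may stall or cause elimination. The fallback sets out from 16 and comes back at 17. 2,2-Dimethoxypropane with PPTS gives the 4,5-acetonide of 16 F5. Cp2TiMe2 (toluene, 65 °C, Petasis olefination) gives the 4,5-acetonide of 17 F6. Aqueous 80% AcOH at 40 °C releases 17.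

**Further compounds**
F1 | step 5 | (3aR,8S,8aR)-8,8a-epoxy-3a-methyl-3,3a,6,7,8,8a-hexahydroazulen-1(2H)-one (epoxide oxygen α) | C1C[C@@H]3O[C@]32[C@](C)(CCC2=O)C=C1
F2 | step 5 | (3aR,8S,8aS)-8-hydroxy-3a-methyl-3,3a,6,7,8,8a-hexahydroazulen-1(2H)-one | C1C[C@H](O)[C@@H]2[C@](C)(CCC2=O)C=C1
F3 | step 5 | (1R,3aR,8S,8aS)-3a-methyl-1-(propan-2-yl)-1,2,3,3a,6,7,8,8a-octahydroazulene-1,8-diol | C1C[C@H](O)[C@@H]2[C@](C)(CC[C@@]2(O)C(C)C)C=C1
F4 | step 6 | 6-hydroxy derivative of 13 (C6 configuration undefined) | OC1C[C@H](OC(=O)CC(C)C)[C@@H]2[C@](C)(CC[C@@]2(O)C(C)C)C=C1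
F5 | step 8 | 4,5-acetonide of 16 | O=C1C[C@H](OC(=O)CC(C)C)[C@@H]2[C@](C)(CC[C@@]2(O)C(C)C)[C@@H]3OC(C)(C)O[C@H]13
F6 | step 8 | 4,5-acetonide of 17 | C=C1C[C@H](OC(=O)CC(C)C)[C@@H]2[C@](C)(CC[C@@]2(O)C(C)C)[C@@H]3OC(C)(C)O[C@H]13
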